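Late in oak the links creep, from 46.8% at 40.0 min to 53.8% at 120 min, with 2.6% of the first end groups still free, so the free share is the thing to watch.

| flask | first end groups | second end groups | remark | time |
|---|---|---|---|---|
| oak | 0.050 M | 0.050 M | run made earlier |  |
| ash | 0.050 M | 0.034 M | run made earlier |  |
| maple | 0.050 M | 0.075 M | run made earlier |  |
| autumn | 0.050 M (fed, over 2.0 h) | 0.0500 M | all else is in the flask from the start; the feed brings no volume worth counting | 3.0 h |
| winter | 0.050 M | 0.0500 M (fed, over 2.0 h) | all else is in the flask from the start; the feed brings no volume worth counting | 3.0 h |
| midnight | 0.050 M | 0.0500 M | everything together at the start | 3.0 h |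

oak run (percent of the first end groups charged)

| time / min | links / % | first end groups / % |
|---|---|---|
| 8.00 | 28.3 | 48.1 |
| 20.0 | 41.0 | 20.5 |
| 40.0 | 46.8 | 7.2 |
| 60.0 | 49.0 | 6.5 |
| 80.0 | 50.1 | 2.4 |
| 120 | 53.8 | 2.6 |

ash run (percent of the first end groups charged)

| time / h | links / % | first end groups / % |
|---|---|---|
| 0.200 | 25.5 | 47.6 |
| 0.667 | 39.8 | 21.0 |
| 1.00 | 45.6 | 15.7 |
| 1.50 | 47.0 | 11.5 |
| 2.50 | 50.5 | 7.4 |
| 3.00 | 48.7 | 7.0 |

maple run (percent of the first end groups charged)

| time / h | links / % | first end groups / % |
|---|---|---|
| 0.200 | 38.6 | 19.7 |
| 0.667 | 51.0 | 4.9 |
| 1.00 | 55.5 | 2.2 |
| 1.50 | 56.5 | 0.7 |
| 2.50 | 60.0 | 1.0 |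
| 3.00 | 58.6 | 2.4 |

(readings scatter by 1 percentage point)

- for released group the idle adduct is counted in
- on the list of suspects stand: first end groups + released group <-> idle adduct; second end groups -> decomposed reagent; first end groups + second end groups -> links + released group

1. which flask leads in amount of links, in percent of the first end groups charged ("all alike" within 1.5 percentage points) (autumn / winter / midnight / all alike)
2. how much links is there at the end, in percent of the first end groups charged: autumn
3. how much links is there at the end, in percent of the first end groups charged: winter
4. how much links is there at the end, in percent of the first end groups charged: midnight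

Taken as written on the list of suspects, coupling and decay are both first order in second end groups, so dividing one rate by the other removes time and leaves links made per second end group decomposed, proportional to the free share, the first end groups still free as a fraction of their charge. The proportionality factor, at a charge of first end groups of 0.050 M, is the race number, a selectivity factor per unit free share.

Ash reads it. Ash ends near 49.6% links. Counting its other second end groups as decomposed gives 2.70 links per decomposed one. Its free share, taken roughly as the mean of its first two readings, is about 34.3%, so the race number reads about 7.86, and the race is even, one link per decomposed second end group, at a free share of about 12.7%.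

Oak has midnight's charges:

| Oak, time | Free share | Links per decomposed |
|---|---|---|
| 8.00 min | 48.1% | 3.78 |
| 20.0 min | 20.5% | 1.61 |
| 40.0 min | 7.2% | 0.566 |

By 8.00 min in oak, each link has cost 1.83 first end groups by the readings, close to one coupled and one parked as idle adduct. Oak's free share is then roughly the charge minus two per link, so on this reckoning oak's race turns even near 43.6% links. Oak's free share passes even between the second and third rows of the table, and on this reckoning decay leads in oak afterwards.

This reckoning puts midnight a little above 53.8%. Links in winter stay below the second end groups fed, so winter needs at least 0.873 h of feed to reach those links, later than oak's 40.0 min, and winter should trail midnight at the end. Autumn's free share cannot exceed what has been fed, so it stays below even for at least 0.254 h while second end groups decay, and it should come third.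

The forecast differs, putting winter first with autumn 47% (42% to 52%), winter 56% (52% to 60%) and midnight 55% (53% to 58%): “Winter's lead over midnight is narrow.”

midnight leads with 54.5%, against 52.5% for winter and 44.4% for autumn.

    first end groups + released group ⇌ idle adduct, settled at all times (K = 3090 M⁻¹)
    second end groups → decomposed reagent (k = 0.00735 min⁻¹)
    first end groups + second end groups → links + released group (k = 1.22 M⁻¹ min⁻¹)

At 3.00 h winter still holds 19.4% of its second end groups, against 9.49% in midnight. Autumn's mean free share over the first 2.0 h is 12.7%, so the race number estimates 0.999 links per decomposed second end group for autumn. At 2.00 h autumn holds 37.9% links and has 45.7% of its second end groups decomposed, which is 0.830 per decomposed one.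

The readings were computed from invented constants, and the scatter is random.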